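The runs are calculated for an exercise; the scatter is artificial.

The solid substrate tells you what to measure here: how much of it leaves the solid.

| flask | solid substrate | remark | time |
|---|---|---|---|
| spring | 6.7 × 10⁻⁴ M | run made earlier |  |
| winter | 0.0015 M | run made earlier |  |
| flask | 0.0010 M |  | 30 min |

| run | time / min | solid substrate / % | target / % |
|---|---|---|---|
| spring | 2.50 | 57.1 | 12.4 |
| spring | 8.00 | 56.8 | 12.2 |
| spring | 12.0 | 55.5 | 11.6 |
| spring | 20.0 | 57.9 | 14.8 |
| spring | 30.0 | 55.1 | 12.4 |
| spring | 40.0 | 55.5 | 12.8 |
| winter | 3.00 | 80.9 | 3.8 |
| winter | 5.00 | 80.6 | 6.1 |
| winter | 8.00 | 81.3 | 4.2 |
| winter | 12.0 | 81.2 | 5.3 |
| winter | 20.0 | 80.6 | 6.7 |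
| winter | 40.0 | 78.8 | 7.5 |

(readings scatter by 1 percentage point)

- given per volume of solution although it is solid: solid substrate
- steps that have been proposed: starting material <-> target; starting material <-> isomer of the product; solid substrate <-> starting material
- at the start none of the solid substrate is in solution
- what has only dissolved of solid substrate counts as not reacted
- the reaction counts as stopped when no species that holds the solid substrate changes by six tenths of a point or more over the second half of the time

- which holds at 30 min: what has brought the reaction to rest, or that it has not come to rest (for what has run out or reacted, a solid counts together with what of it has only dissolved) (it is still moving / all of the solid substrate has reacted / forward and back rates have come level)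
- part of the solid substrate that has turned into other species by 30 min (what has only dissolved does not count)
- how much target there is at 30 min, in percent of the solid substrate charged
- amount of target if the flask were left three thousand times as long, in percent of the solid substrate charged

Turn the time first. A reaction still under way would lower the solid from reading to reading. From first reading to last, the solid falls 1.6 percentage points in the spring run and 2.1 points in the winter run, with 1 point of scatter on each reading. I read both as flat, so I expect forward and back rates level in the new flask by 30 min.

Now turn the charge c. If a fixed share reacted, the percentages would not move with c. They do: the solid averages 56.3% in spring and 80.6% in winter. So multiply the share gone by c: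

spring: 2.93 × 10⁻⁴ M

winter: 2.91 × 10⁻⁴ M

The two agree. Call this S, the apparent solubility: the concentration of charged material that solution holds in all its forms. Target averages the same way, giving T = 8.51 × 10⁻⁵ M from spring.

For the new flask I reckon:

solid left, (c − S)/c: 70.7%

target, T/c: 8.51%

S does not split dissolved starting material from isomer, so I bracket conversion, from 8.51% to 29.3%. At rest, I expect target to stay put over the long wait that is asked about.

The forecast parts from me on rest and on the long wait: it says it is still moving, with conversion 9.6%, target 8.5% and 4% after the long wait, citing “a slow leak to the unseen isomer”.

The new flask gives this verdict: forward and back rates have come level. Its conversion is 24.4%, its target 7.95%, and its target after the long wait 7.95%.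

    starting material ⇌ target (K = 1.50, k = 0.230 s⁻¹)
    starting material ⇌ isomer of the product (K = 3.10, k = 0.120 s⁻¹)
    solid substrate ⇌ starting material, rate k3*(cs3 - [starting material]) while solid is left; crystals form when [starting material] > cs3 (solubility = 0.0530 mM, k = 0.190 s⁻¹)

In this flask, half of the dissolving turnover up to 30 min is done by 0.499 min and half of the isomer path's by 0.684 min. The backward turnover on the target path is 99.6% of its forward one. Now use S: S/c is 29.3% of this charge, and taking off the 5.30% of dissolved starting material leaves 24.0% converted, with isomer at 16.4%.

With 4.0 × 10⁻⁴ M charged, S leaves 26.7% solid and T gives 21.3% target. That flask stands at 25.8% solid and 19.9% target.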